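The oxolane (O1, C2 bearing ring B, C3 bearing CH2OH, C4 bearing the benzyl group, C5) holds the CH2OH carbon and the benzylic CH2 cis on C3 and C4, and both are attached to neighbouring carbons of ring A, one through the eventual 2-methoxy oxygen. They are therefore drawn together into a cis-fused tetralin whose aryl–C(=O) bond is later exchanged for aryl–O. A photoenolisation/Diels–Alder reaction of 4,5-dimethoxy-2-methylbenzaldehyde with (5R)-5-(l-menthyloxy)furan-2(5H)-one forms the C3–CH(OH) and C4–CH2 bonds, the carbocycle and the C3/C4 configuration in one operation; the lactone carbonyl then becomes C2 and the acetal carbon C5.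

Key step: step 3

Remark: atom labels follow the target oxolane (O1, C2–C5), with C9 the carbinol carbon that ends as the CH2OH carbon and C10 the benzylic CH2, and the target is read as the all-cis (2R,3R,4R) isomer; because a 5-alkoxy lactone is a masked aldehyde that an aryllithium would attack after ring opening, C5 is reduced to CH2 before ring B is introduced, and C9–O is carried as a triisopropylsilyl ether through the Lewis-acid step.

Step 1
Reactants: 1 furfural
Product: 2 5-hydroxyfuran-2(5H)-one (racemic cyclic hemiacetal)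
Conditions: O2, methylene blue (cat.), MeOH, hν (visible), 20 °C
Reagents that add atoms: dioxygen, O=O
Why: Dye-sensitised photooxygenation, in which singlet oxygen adds across the furan diene in a (4+2) sense and methanol then excises the formyl carbon as methyl formate, is the standard entry to this hydroxybutenolide; its hemiacetal centre is labile and needs no control.

Step 2
Reactants: 2 5-hydroxyfuran-2(5H)-one; 3 (−)-menthol
Product: 4 (5R)-5-(l-menthyloxy)furan-2(5H)-one
Conditions: camphorsulfonic acid (cat.), toluene, reflux, Dean–Stark; crystallisation from petroleum ether, mother liquor re-equilibrated with acid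
Reagents that add atoms: none
Why: Acid-catalysed acetalisation of the cyclic hemiacetal (pseudo-ester formation) gives both C5 epimers, which interconvert under acid, so the less soluble 5R epimer should be collected by crystallisation-induced diastereomer transformation.

Step 3
Reactants: 5 4,5-dimethoxy-2-methylbenzaldehyde; 4 (5R)-5-(l-menthyloxy)furan-2(5H)-one
Product: 7 cis-fused hydroxy lactone acetal (3R,3aR,9R,9aR)-9-hydroxy-6,7-dimethoxy-3-(l-menthyloxy)-3a,4,9,9a-tetrahydronaphtho[2,3-c]furan-1(3H)-one, via (E)-dienol 6 (not isolated)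
Conditions: hν (350–365 nm, Pyrex), 4 (2 equiv), degassed toluene, 20 °C
Reagents that add atoms: none
Why: Excitation of 5 (n,π*) and intersystem crossing are followed by 1,5-hydrogen transfer from the ortho-methyl group to the carbonyl oxygen; the (Z)-dienol reverts to 5, whereas the longer-lived, dearomatised (E)-dienol 6 is trapped by butenolide 4 in a thermal, concerted, suprafacial (4+2) cycloaddition that restores the aromatic sextet (photoenolisation/Diels–Alder reaction, known for o-methylbenzaldehydes with enoates and butenolides). The six-membered carbocycle is closed by intermolecular cycloaddition across the C3=C4 bond of the lactone, forming C3–C9 and C4–C10, so the ring fusion is necessarily cis. C3 and C4 take their absolute configuration from the C5 menthyloxy group, which shields one face of the furanone and forces the diene to approach anti to it. C9 arises from the endo transition state (hydroxyl cis to the lactone carbonyl, helped by an O–H···O=C hydrogen bond), and its configuration is of no consequence because C9 is oxidised in step 9. The step needs ortho regiochemistry, which the 1-hydroxydiene polarisation supplies: the larger HOMO coefficient at the CH2 terminus pairs with the β-carbon (C4) of the enoate and the carbinol terminus with the α-carbon (C3). An excess of 4, which does not absorb at these wavelengths, and exclusion of oxygen should keep the short-lived dienol from decaying unproductively.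

Step 4
Reactants: 7 cis-fused hydroxy lactone acetal
Product: 8 silyl ether (3R,3aR,9R,9aR)-6,7-dimethoxy-3-(l-menthyloxy)-9-[(triisopropylsilyl)oxy]-3a,4,9,9a-tetrahydronaphtho[2,3-c]furan-1(3H)-one
Conditions: TIPSOTf, 2,6-lutidine, CH2Cl2, −40 to 0 °C
Reagents that add atoms: triisopropylsilyl trifluoromethanesulfonate, CC(C)[Si](OS(=O)(=O)C(F)(F)F)(C(C)C)C(C)C
Why: Silyl triflate/hindered base O-silylation of the secondary benzylic alcohol installs a bulky, weakly Lewis-basic ether that masks C9–O through the organolithium and BF3 steps without touching a stereocentre.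

Step 5
Reactants: 8 silyl ether
Product: 11 cis-fused lactone (3aR,9R,9aR)-6,7-dimethoxy-9-[(triisopropylsilyl)oxy]-3a,4,9,9a-tetrahydronaphtho[2,3-c]furan-1(3H)-one, via aldehyde carboxylate 9 (not isolated), via hydroxy carboxylate 10 (not isolated)
Conditions: NaBH4 (excess), aq KOH, THF–MeOH, 0 °C; then 1 M HCl to pH 3, 20 °C
Reagents that add atoms: potassium hydroxide, [K+].[OH-] (its oxygen is built into the carboxylate of 9 and 10 and can remain in the lactone carbonyl group of 11)
Why: Saponification/borohydride reduction/relactonisation of a γ-alkoxy lactone: hydroxide opens the pseudo-ester, the hemiacetal sheds menthol, the freed aldehyde 9 is reduced at once by the borohydride already present (faster than enolisation at C4), and acidification recloses the cis hydroxy acid, so C5 becomes CH2 with C3 and C4 untouched.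

Step 6
Reactants: 11 cis-fused lactone; 12 5-bromo-1,2,3-trimethoxybenzene
Product: 14 lactol (3aR,9R,9aR)-6,7-dimethoxy-1-(3,4,5-trimethoxyphenyl)-9-[(triisopropylsilyl)oxy]-1,3,3a,4,9,9a-hexahydronaphtho[2,3-c]furan-1-ol (both C1 epimers; in equilibrium with the open γ-hydroxy ketone), via 3,4,5-trimethoxyphenyllithium 13 (not isolated)
Conditions: 12, n-BuLi, THF, −78 °C; then 11, −78 °C; aq NH4Cl
Reagents that add atoms: n-butyllithium, [Li]CCCC (lithium, into intermediate 13 only; nothing but hydrogen into 14)
Why: Bromine–lithium exchange gives aryllithium 13, which should add once to the γ-lactone carbonyl at −78 °C because the lithium hemiketal alkoxide persists until the quench (organolithium addition to a lactone); the new C2 centre may stay a mixture since it is flattened in step 7.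

Step 7
Reactants: 14 lactol
Product: 16 all-cis oxolane (1R,3aR,9R,9aS)-6,7-dimethoxy-1-(3,4,5-trimethoxyphenyl)-9-[(triisopropylsilyl)oxy]-1,3,3a,4,9,9a-hexahydronaphtho[2,3-c]furan, via oxocarbenium ion 15 (not isolated)
Conditions: Et3SiH, BF3·OEt2, CH2Cl2, −78 °C; aq NaHCO3 quench at −78 °C
Reagents that add atoms: none
Why: Ionic hydrogenation of a lactol: BF3 ionises the aryl-stabilised hemiketal to oxocarbenium ion 15 and Et3SiH should deliver hydride to the convex face, anti to the C3–C9 bond of the cis-fused carbocycle, so that ring B ends cis to the C3 and C4 substituents (2R), while the hindered C9 silyl ether should not ionise at −78 °C.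

Step 8
Reactants: 16 all-cis oxolane
Product: 17 alcohol (1R,3aR,9R,9aR)-6,7-dimethoxy-1-(3,4,5-trimethoxyphenyl)-1,3,3a,4,9,9a-hexahydronaphtho[2,3-c]furan-9-ol
Conditions: Bu4NF, THF, 0 to 40 °C
Reagents that add atoms: none
Why: Fluoride-mediated desilylation, driven by the strong Si–F bond, should free the C9 alcohol without affecting ethers or stereocentres.

Step 9
Reactants: 17 alcohol
Product: 18 tetralone (1R,3aR,9aS)-6,7-dimethoxy-1-(3,4,5-trimethoxyphenyl)-3,3a,4,9a-tetrahydronaphtho[2,3-c]furan-9(1H)-one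
Conditions: Dess–Martin periodinane, NaHCO3, CH2Cl2, 0 to 20 °C
Reagents that add atoms: none
Why: Dess–Martin oxidation of the secondary benzylic alcohol under bicarbonate buffer should give the aryl ketone without epimerisation at C3 or β-elimination of the ring oxygen.

Step 10
Reactants: 18 tetralone
Product: 19 aryl ester (7,8-dimethoxy-4,5-dihydro-1-benzoxepin-2(3H)-one cis-fused across its C3–C4 bond to the oxolane; oxolane C2 R bearing ring B; C3 S; C4 R)
Conditions: mCPBA, NaHCO3, CH2Cl2, 0 to 20 °C
Reagents that add atoms: 3-chloroperoxybenzoic acid, OOC(=O)c1cccc(Cl)c1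
Why: Baeyer–Villiger oxidation: after peracid addition to the ketone, the aryl carbon, activated by its para-methoxy group, should migrate in preference to the secondary C3, which is inductively deactivated by the β-oxygen O1, so oxygen enters the aryl–C9 bond with C3 unchanged.

Step 11
Reactants: 19 aryl ester
Product: 20 phenol [(2R,3R,4R)-4-(2-hydroxy-4,5-dimethoxybenzyl)-2-(3,4,5-trimethoxyphenyl)oxolan-3-yl]methanol
Conditions: LiAlH4, THF, 0 °C; then aq potassium sodium tartrate (KNaC4H4O6)
Reagents that add atoms: none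
Why: LiAlH4 reduction of the aryl ester should release the ring A phenol and turn C9 into the primary alcohol carbon without touching a stereocentre.

Step 12
Reactants: 20 phenol
Product: 21 [(2R,3R,4R)-4-(2,4,5-trimethoxybenzyl)-2-(3,4,5-trimethoxyphenyl)oxolan-3-yl]methanol (CNP0238280.1)
Conditions: MeI, K2CO3, acetone, reflux
Reagents that add atoms: iodomethane, CI
Why: Williamson O-methylation under carbonate base is selective for the phenol (pKa about 10) over the primary alcohol and completes the 2,4,5-trimethoxybenzyl group.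

**Compound list**

1 | furfural (furan-2-carbaldehyde) | O=Cc1ccco1 | starting material
2 | 5-hydroxyfuran-2(5H)-one (racemic) | O=C1C=CC(O)O1 | intermediate
3 | (−)-menthol, (1R,2S,5R)-2-isopropyl-5-methylcyclohexan-1-ol | CC(C)[C@@H]1CC[C@@H](C)C[C@H]1O | starting material
4 | (5R)-5-{[(1R,2S,5R)-2-isopropyl-5-methylcyclohexyl]oxy}furan-2(5H)-one | O=C1C=C[C@H](O[C@@H]2C[C@H](C)CC[C@H]2C(C)C)O1 | intermediate
5 | 4,5-dimethoxy-2-methylbenzaldehyde | Cc1cc(OC)c(OC)cc1C=O | starting material
6 | (E)-(3,4-dimethoxy-6-methylidenecyclohexa-2,4-dien-1-ylidene)methanol (photodienol, hydroxyl pointing away from the methylidene group) | O/C=C1/C(=C)C=C(OC)C(OC)=C1 | intermediate (not isolated)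
7 | (3R,3aR,9R,9aR)-9-hydroxy-6,7-dimethoxy-3-(l-menthyloxy)-3a,4,9,9a-tetrahydronaphtho[2,3-c]furan-1(3H)-one (cis ring fusion, menthyloxy trans to it, hydroxyl cis to the lactone carbonyl) | O=C1O[C@@H](O[C@@H]2C[C@H](C)CC[C@H]2C(C)C)[C@@H]3Cc4cc(OC)c(OC)cc4[C@H](O)[C@H]13 | intermediate
8 | (3R,3aR,9R,9aR)-6,7-dimethoxy-3-(l-menthyloxy)-9-[(triisopropylsilyl)oxy]-3a,4,9,9a-tetrahydronaphtho[2,3-c]furan-1(3H)-one | O=C1O[C@@H](O[C@@H]2C[C@H](C)CC[C@H]2C(C)C)[C@@H]3Cc4cc(OC)c(OC)cc4[C@H](O[Si](C(C)C)(C(C)C)C(C)C)[C@H]13 | intermediate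
9 | potassium (1R,2R,3R)-3-formyl-6,7-dimethoxy-1-[(triisopropylsilyl)oxy]-1,2,3,4-tetrahydronaphthalene-2-carboxylate | O=C[C@@H]1Cc2cc(OC)c(OC)cc2[C@H](O[Si](C(C)C)(C(C)C)C(C)C)[C@@H]1C(=O)[O-].[K+] | intermediate (not isolated)
10 | potassium (1R,2R,3R)-3-(hydroxymethyl)-6,7-dimethoxy-1-[(triisopropylsilyl)oxy]-1,2,3,4-tetrahydronaphthalene-2-carboxylate | OC[C@@H]1Cc2cc(OC)c(OC)cc2[C@H](O[Si](C(C)C)(C(C)C)C(C)C)[C@@H]1C(=O)[O-].[K+] | intermediate (not isolated)
11 | (3aR,9R,9aR)-6,7-dimethoxy-9-[(triisopropylsilyl)oxy]-3a,4,9,9a-tetrahydronaphtho[2,3-c]furan-1(3H)-one | O=C1OC[C@@H]3Cc4cc(OC)c(OC)cc4[C@H](O[Si](C(C)C)(C(C)C)C(C)C)[C@H]13 | intermediate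
12 | 5-bromo-1,2,3-trimethoxybenzene | COc1cc(Br)cc(OC)c1OC | starting material
13 | 3,4,5-trimethoxyphenyllithium | [Li]c1cc(OC)c(OC)c(OC)c1 | intermediate (not isolated)
14 | (3aR,9R,9aR)-6,7-dimethoxy-1-(3,4,5-trimethoxyphenyl)-9-[(triisopropylsilyl)oxy]-1,3,3a,4,9,9a-hexahydronaphtho[2,3-c]furan-1-ol (both C1 epimers) | COc1cc(cc(OC)c1OC)C1(O)OC[C@@H]3Cc4cc(OC)c(OC)cc4[C@H](O[Si](C(C)C)(C(C)C)C(C)C)[C@H]13 | intermediate
15 | cyclic oxocarbenium ion derived from 14 (O1=C2 cation bearing ring B, hydroxytrifluoroborate counter-ion) | COc1cc(cc(OC)c1OC)C1=[O+]C[C@@H]3Cc4cc(OC)c(OC)cc4[C@H](O[Si](C(C)C)(C(C)C)C(C)C)[C@H]13.O[B-](F)(F)F | intermediate (not isolated)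
16 | (1R,3aR,9R,9aS)-6,7-dimethoxy-1-(3,4,5-trimethoxyphenyl)-9-[(triisopropylsilyl)oxy]-1,3,3a,4,9,9a-hexahydronaphtho[2,3-c]furan (ring B cis to both ring-fusion bonds) | COc1cc(cc(OC)c1OC)[C@@H]1OC[C@@H]3Cc4cc(OC)c(OC)cc4[C@H](O[Si](C(C)C)(C(C)C)C(C)C)[C@H]13 | intermediate
17 | (1R,3aR,9R,9aR)-6,7-dimethoxy-1-(3,4,5-trimethoxyphenyl)-1,3,3a,4,9,9a-hexahydronaphtho[2,3-c]furan-9-ol | COc1cc(cc(OC)c1OC)[C@@H]1OC[C@@H]3Cc4cc(OC)c(OC)cc4[C@H](O)[C@H]13 | intermediate
18 | (1R,3aR,9aS)-6,7-dimethoxy-1-(3,4,5-trimethoxyphenyl)-3,3a,4,9a-tetrahydronaphtho[2,3-c]furan-9(1H)-one | COc1cc(cc(OC)c1OC)[C@@H]1OC[C@@H]3Cc4cc(OC)c(OC)cc4C(=O)[C@H]13 | intermediate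
19 | 7,8-dimethoxy-4,5-dihydro-1-benzoxepin-2(3H)-one cis-fused across C3–C4 to the oxolane (oxolane numbering: 2R with ring B, 3S, 4R) | COc1cc(cc(OC)c1OC)[C@@H]1OC[C@@H]3Cc4cc(OC)c(OC)cc4OC(=O)[C@H]13 | intermediate
20 | [(2R,3R,4R)-4-(2-hydroxy-4,5-dimethoxybenzyl)-2-(3,4,5-trimethoxyphenyl)oxolan-3-yl]methanol | Oc1cc(OC)c(OC)cc1C[C@H]1CO[C@@H](c2cc(OC)c(OC)c(OC)c2)[C@H]1CO | intermediate
21 | [(2R,3R,4R)-4-(2,4,5-trimethoxybenzyl)-2-(3,4,5-trimethoxyphenyl)oxolan-3-yl]methanol | COc1cc(OC)c(OC)cc1C[C@H]1CO[C@@H](c2cc(OC)c(OC)c(OC)c2)[C@H]1CO | target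

Total step count: 12.
Longest linear sequence: 12 steps (furfural 1 to target 21); 10 steps from the purchased aldehyde 5.

**Steps most likely to fail**

1. Step 3. The electron-rich aldehyde may photoenolise inefficiently, because a low-lying π,π* triplet slows hydrogen abstraction, and the dienol may revert before the butenolide traps it. Leakage of facial or regiochemical control is a secondary concern. The fallback sets out from 5 and 4 and returns at 7, making the same two bonds by ionic means. Aldehyde 5 is oxidised (NaClO2, NaH2PO4, 2-methyl-2-butene, t-BuOH–H2O) to 4,5-dimethoxy-2-methylbenzoic acid F1 and esterified (MeI, K2CO3, DMF) to methyl 4,5-dimethoxy-2-methylbenzoate F2. Its benzylic anion (LiN(i-Pr)2, THF, −78 °C) should add in conjugate fashion to 4 anti to the menthyloxy group, forming C4–C10. The lactone enolate so formed should close onto the ester, forming C3–C9 (Michael–Dieckmann annulation of a toluate anion). This gives the cis-fused β-keto lactone (3R,3aR,9aR)-6,7-dimethoxy-3-(l-menthyloxy)-3a,4-dihydronaphtho[2,3-c]furan-1,9(3H,9aH)-dione F3. Reduction of its ketone (NaBH4, MeOH, −20 °C, hydride on the convex face) should return 7.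

2. Step 7. The benzylic C9–O bond, which would give a para-methoxy-stabilised cation, may ionise in competition with C2, with loss of the silyloxy group, or hydride delivery may discriminate the faces incompletely. The fallback sets out from 14 and returns at 16 without any Lewis acid. The open hydroxy ketone form of 14 is reduced under reagent control (2-methyl-CBS-oxazaborolidine, used as whichever enantiomer delivers F4; BH3·SMe2, THF) to the benzylic diol (1R,2S,3R)-tetralin 2-[(R)-hydroxy(3,4,5-trimethoxyphenyl)methyl]-3-(hydroxymethyl) derivative F4. Its primary hydroxyl is sulfonylated selectively (TsCl, Et3N, cat. DMAP, CH2Cl2, 0 °C) to the monotosylate F5. KOt-Bu in THF then closes the oxolane by 5-exo-tet Williamson etherification at C5, with retention at C2, to give 16.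

3. Step 10. Peracid addition to the hindered, electron-rich aryl ketone may be slow, the secondary C3 may migrate in competition (giving the isomeric lactone), and the two polymethoxyarenes may be over-oxidised. The fallback sets out from 17 and returns at 20, so that steps 9 to 11 are bypassed. Alcohol 17 is converted with H2O2 and catalytic TsOH (Et2O, 0 °C) into the benzylic hydroperoxide, 9-hydroperoxy analogue of 17 F6. Its acid-promoted Hock rearrangement (cat. TsOH, CH2Cl2, 0 °C, then water) should let only the electron-rich aryl group migrate to oxygen and give the seven-membered aryl hemiacetal, oxolane-fused 7,8-dimethoxy-2,3,4,5-tetrahydro-1-benzoxepin-2-ol F7. NaBH4 (MeOH, 0 °C) should reduce its open hydroxy aldehyde form to 20.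

**Further compounds**

F1 | step 3 | 4,5-dimethoxy-2-methylbenzoic acid | Cc1cc(OC)c(OC)cc1C(=O)O
F2 | step 3 | methyl 4,5-dimethoxy-2-methylbenzoate | Cc1cc(OC)c(OC)cc1C(=O)OC
F3 | step 3 | (3R,3aR,9aR)-6,7-dimethoxy-3-(l-menthyloxy)-3a,4-dihydronaphtho[2,3-c]furan-1,9(3H,9aH)-dione (keto form shown; largely enolised) | O=C1O[C@@H](O[C@@H]2C[C@H](C)CC[C@H]2C(C)C)[C@@H]3Cc4cc(OC)c(OC)cc4C(=O)[C@H]13
F4 | step 7 | (R)-[(1R,2S,3R)-3-(hydroxymethyl)-6,7-dimethoxy-1-[(triisopropylsilyl)oxy]-1,2,3,4-tetrahydronaphthalen-2-yl](3,4,5-trimethoxyphenyl)methanol | OC[C@@H]1Cc2cc(OC)c(OC)cc2[C@H](O[Si](C(C)C)(C(C)C)C(C)C)[C@@H]1[C@@H](O)c1cc(OC)c(OC)c(OC)c1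
F5 | step 7 | primary p-toluenesulfonate of F4 | Cc1ccc(cc1)S(=O)(=O)OC[C@@H]1Cc2cc(OC)c(OC)cc2[C@H](O[Si](C(C)C)(C(C)C)C(C)C)[C@@H]1[C@@H](O)c1cc(OC)c(OC)c(OC)c1
F6 | step 10 | (1R,3aR,9aS)-9-hydroperoxy-6,7-dimethoxy-1-(3,4,5-trimethoxyphenyl)-1,3,3a,4,9,9a-hexahydronaphtho[2,3-c]furan (C9 epimers) | COc1cc(cc(OC)c1OC)[C@@H]1OC[C@@H]3Cc4cc(OC)c(OC)cc4C(OO)[C@H]13
F7 | step 10 | oxolane-fused 7,8-dimethoxy-2,3,4,5-tetrahydro-1-benzoxepin-2-ol (aryl hemiacetal; epimers at the hemiacetal carbon) | COc1cc(cc(OC)c1OC)[C@@H]1OC[C@@H]3Cc4cc(OC)c(OC)cc4OC(O)[C@H]13
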